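The question was how much of the solid monomer stood in chains after 10 d, in a flask where it must dissolve before anything can use it.

solid monomer 0.20 M; protic impurity 0.0200 M; initiator 0.2 mol%; time 10 d

    free monomer + initiator → living end + monomer in chains (k1 = 0.11 L mol⁻¹ h⁻¹)
    free monomer + living end → monomer in chains + living end, rate k2*[living end]*[free monomer] (k2 = 150 L mol⁻¹ h⁻¹)
    solid monomer ⇌ free monomer, rate k3*(cs3 - [free monomer]) while solid is left; crystals form when [free monomer] > cs3 (cs3 = 0.15 M, k3 = 0.0061 h⁻¹)
    initiator ⇌ dormant form (K4 = 8.0, k4 = 0.0086 h⁻¹)
    protic impurity + free monomer → quenched substrate (k5 = 1.8 L mol⁻¹ h⁻¹)

1. the monomer in chains standing at 10 d, as a percentage of the solid monomer charged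
2. concentration of free monomer in solution at 5.0 d, in percent of saturation
3. the change that raises the amount of monomer in chains at 10 d, in percent of the solid monomer charged most ("none" if none brings more than 2 percentage points) (teal / grey / blue / none)
4. amount of monomer in chains at 10 d, in percent of the solid monomer charged, after grey

- teal: doubling the amount of initiator, all else as stated
- grey: doubling the dissolution coefficient of step 3, all else as stated
- blue: doubling the solubility in step 3, all else as stated

- as a solid, counted per litre of solution: solid monomer
- at the start none of the solid monomer is in solution
- run time (flask): 10 d

I wrote the balance of the initiator, the reagent charged in smaller amount than the protic impurity: free initiator, its dormant form (the resting state) and living ends add up to the charge of 4.00 × 10⁻⁴ M. From it I carried the split number, 150 L mol⁻¹ h⁻¹ times that charge over 0.0061 h⁻¹, which came to 9.84, the ratio of consumption to dissolution with the whole charge living. Setting dissolution equal to consumption, free monomer levels off at saturation divided by one plus the split number times the live share of the charge.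

Suppose first that the whole charge lived at once. The split number is larger than one, so free monomer levelled off in that version at 9.23% of saturation. Dissolving, which can deliver 110% of the solid charged into a solution kept empty, delivered 99.7% at that level, and after what stands free and the protic impurity's part the chains held 82.7% at 10 d. Suppose instead that no initiator lived: the chains stay empty.

The real flask lies between, and its place is the live share. With a relaxation half-life of 2.99 d, free initiator summed over the run equalled the whole charge standing for 4.56 d. With the full charge of protic impurity present, dissolving and quenching balance at 0.0217 M of free monomer; I took that one level as a rough figure for the whole of that time, which gave a live share of 26.2%. That put the plateau at 28.0% of saturation, and I used this for 5.0 d too. Supply at that level, less what stands free, less the impurity's part, gave 48.1% in chains. Teal leaves the supply as it is, while grey and blue double it, so I favoured those two but could not part them.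

The forecast, slightly above mine, gave 52%, 32%, blue and 82%, holding that “Dissolution is the bottleneck”.

The flask gave 50.6% in chains, 83.3% after grey, and blue as best, with a gain of 35 percentage points against 33 points for grey. Free monomer stood at 31.6% of saturation at 5.0 d. Living ends stood at 1.10 × 10⁻⁴ M at 10.0 d, which makes the split number 2.71 and the plateau 27.0%, against 28.9% of saturation standing. In the flask charged with 0.05 mol% of initiator, living ends of 3.20 × 10⁻⁵ M make it 0.787 and the plateau 56.0%, and free monomer there stood at 53.5% of saturation.

The rate constants are those of an exercise; the run is a simulation.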